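**Charge against time.** Theta gets twice the L of eta but 3.75 times its time, under the same held G, so you must weigh a larger charge against a longer run.

| flask | L | G | remark | time |
|---|---|---|---|---|
| north-west | 14 mM | 2.8 mM (held) | run made earlier |  |
| south-west | 30 mM | 2.8 mM (held) | run made earlier |  |
| theta | 20 mM | 2.8 mM (held) |  | 15 min |
| eta | 10 mM | 2.8 mM (held) |  | 4.0 min |

| run | time / min | E / % | L / % |
|---|---|---|---|
| north-west | 0.667 | 2.3 | 96.8 |
| north-west | 1.00 | 3.3 | 94.9 |
| north-west | 2.00 | 8.7 | 86.9 |
| north-west | 4.00 | 21.5 | 70.4 |
| north-west | 8.00 | 38.7 | 41.4 |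
| south-west | 0.667 | 1.9 | 97.6 |
| south-west | 1.00 | 3.7 | 96.2 |
| south-west | 2.00 | 6.9 | 90.3 |
| south-west | 4.00 | 12.4 | 76.8 |
| south-west | 8.00 | 22.7 | 50.4 |

(each reading ± 0.5 percentage points)

- at the start none of G is in solution

- which one finishes higher in amount of E, in percent of the L charged ("neither" within 2 percentage points) (theta / eta / neither)
- amount of E at the end, in percent of the L charged, theta
- amount of E at the end, in percent of the L charged, eta

**Supply number.** Between 2.00 min and 4.00 min the north-west run gains 0.896 mM min⁻¹ of E, while between 2.00 min and 8.00 min the south-west run, with twice the L, gains 0.790 mM min⁻¹, so as read here the pace does not rise with L, a stretch near zero order in L. Taking the south-west pace, multiplying by the time and dividing by the L charged gives 59.2 % for theta and 31.6 % for eta; this is the supply number, the fraction of the charge that this pace turns into E within the run.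

**One number enough?** You can test it on the north-west run at 8.00 min, which it was not read from: it gives 45.1 % against a reading of 38.7 %, an overshoot. So I trust the order, theta ahead, and expect both values to come in lower.

**The forecast.** It says theta, with 45 % and 24 %, lower than my numbers, and it reads the runs as “gas-transfer limitation”.

**The flask.** Theta finishes higher, 46.7 % against 24.8 % for eta, close to the forecast.

    G ⇌ J, rate k1*(csat - [J]) (kL = 0.0112 s⁻¹)
    L + J → E (k = 1.09 L mol⁻¹ s⁻¹)
    L → Q (k = 2.08 × 10⁻⁴ s⁻¹)
    L + E → Z (k = 0.0734 L mol⁻¹ s⁻¹)

**Why theta leads.** The gap between the flasks comes mainly from the time, for eta gives 24.8 % of E as it stands and 63.8 % when it is given theta's time. Eta read at 15.0 min has a supply number of 118 %, twice theta's 59.2 %, and its E then stands above theta's 46.7 %, so at equal time the order turns. That number stands above the full charge, yet E stays at 63.8 %, with 11 % of the L still unreacted.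

All runs are simulated for an exercise; the scatter is artificial.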